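**Retrosynthetic overview** (drimane numbering for the terpenoid carbons)
- Target ⇒ saturated 3-ketone by C1=C2 dehydrogenation; the ring A enone is made last.
- 3-Ketone ⇒ acyclic (2Z,6E)-silyl enol ether: C4–C5 is formed between the ketone α-carbon, made electrophilic as an enolonium on a chiral aryl-λ3-iodane, and the 6E olefin. One cascade closes ring A, then ring B (C9–C10), ends in the exocyclic olefin and sets C5, C9 and C10.
- Silyl enol ether ⇒ isopropenyl ketone (1,4-hydrosilylation fixes the enol regiochemistry) ⇒ allylic bromide + dienolate of methyl isopropenyl ketone (C1–C2).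
- Allylic bromide ⇒ O-neryl isofraxidin ⇒ nerol + isofraxidin; the coumarin is bought intact and the 2Z olefin of nerol encodes the axial CH2OAr.

Assumption 1: the target SMILES is read as (1S,4aS,8aR), i.e. trans ring fusion with the C9 CH2OAr axial, anti to the angular methyl and syn to H-5 (a 9-epi drimane of the enantiomeric series).
Assumption 2: isofraxidin is bought; the iodane diacetate is made beforehand from 2-iodoresorcinol and enantiopure methyl lactate (not counted); either enantiomer can be made this way, and the one that furnishes the sense shown is used.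

Step 1
Reactants: 1 nerol; 2 isofraxidin
Product: 3 7-{[(2Z)-3,7-dimethylocta-2,6-dien-1-yl]oxy}-6,8-dimethoxy-2H-chromen-2-one
Conditions: PPh3, DIAD, THF, 0 °C → rt
Reagents that add atoms: none
Why: Mitsunobu etherification of the acidic, doubly ortho-substituted phenol with a primary allylic alcohol runs under neutral conditions, so the 2Z olefin neither isomerises nor transposes; no stereocentre is formed.

Step 2
Reactants: 3 O-neryl isofraxidin
Product: 4 7-{[(2Z,6E)-8-hydroxy-3,7-dimethylocta-2,6-dien-1-yl]oxy}-6,8-dimethoxy-2H-chromen-2-one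
Conditions: SeO2 (0.3 equiv), t-BuOOH (3 equiv), salicylic acid (0.1 equiv), CH2Cl2, 0 °C → rt, stopped at about 70% conversion
Reagents that add atoms: tert-butyl hydroperoxide CC(C)(C)OO (oxygen source, relayed by catalytic selenium dioxide O=[Se]=O)
Why: Riley allylic oxidation (ene reaction then [2,3]-shift) hydroxylates the (E)-methyl of the terminal, most electron-rich olefin and gives the 6E geometry; the 2Z olefin is deactivated by its allylic aryloxy group.

Step 3
Reactants: 4 allylic alcohol
Product: 5 7-{[(2Z,6E)-8-bromo-3,7-dimethylocta-2,6-dien-1-yl]oxy}-6,8-dimethoxy-2H-chromen-2-one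
Conditions: CBr4, PPh3, CH2Cl2, 0 °C
Reagents that add atoms: carbon tetrabromide BrC(Br)(Br)Br
Why: Appel reaction; SN2 displacement on the oxyphosphonium of a primary allylic alcohol gives the bromide without allylic shift or E/Z change.

Step 4
Reactants: 6 3-methylbut-3-en-2-one; 5 allylic bromide
Product: 8 7-{[(2Z,6E)-3,7,11-trimethyl-10-oxododeca-2,6,11-trien-1-yl]oxy}-6,8-dimethoxy-2H-chromen-2-one, via lithium dienolate 7 (not isolated)
Conditions: LDA (commercial solution), THF, −78 °C, slow addition of 6; then 5, DMPU, −78 → −30 °C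
Reagents that add atoms: none
Why: Kinetic α′-deprotonation gives the cross-conjugated lithium dienolate, which is alkylated SN2 at the primary allylic bromide (enolate alkylation); this forms C1–C2 and installs the isopropenyl ketone that later fixes the enolate regiochemistry.

Step 5
Reactants: 8 isopropenyl ketone
Product: 9 7-{[(2Z,6E)-3,7,11-trimethyl-10-(triethylsilyloxy)dodeca-2,6,10-trien-1-yl]oxy}-6,8-dimethoxy-2H-chromen-2-one
Conditions: Et3SiH (1.2 equiv), RhCl(PPh3)3 (1 mol%), benzene, 50 °C
Reagents that add atoms: triethylsilane CC[SiH](CC)CC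
Why: Rh-catalysed 1,4-hydrosilylation of the enone puts H on the terminal CH2 and Si on O, giving the tetrasubstituted silyl enol ether as a single regioisomer under neutral conditions; the trisubstituted olefins and the coumarin are inert to this catalyst.

Step 6
Reactants: 9 silyl enol ether
Product: 11 7-{[(1S,4aS,8aR)-5,5,8a-trimethyl-2-methylidene-6-oxodecahydronaphthalen-1-yl]methoxy}-6,8-dimethoxy-2H-chromen-2-one, via iodane-bound enolonium 10 (not isolated)
Conditions: ArI(OAc)2 [C2-symmetric dimethyl 2,2′-{[2-(diacetoxy-λ3-iodanyl)-1,3-phenylene]bis(oxy)}dipropanoate, 1.2 equiv; the enantiomer that gives the drawn configuration of 11], BF3·OEt2 (2.4 equiv), 2,6-di-tert-butyl-4-methylpyridine (2 equiv), CH2Cl2 (5 mM), −78 → −40 °C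
Reagents that add atoms: none
Why: Proposed new method: Si→I(III) exchange gives the O-bound enolonium 10, in which the ketone α-carbon C4 is electrophilic; the 6E olefin attacks C4 with loss of ArI (SN2′ at the enol, forming C4–C5), the C10 cation is captured by the 2Z olefin in a chair–chair array and the C8 cation loses a methyl proton to the hindered pyridine. Anti addition across the E olefin gives the trans fusion (C5/C10), and the Z olefin places CH2OAr axial, anti to the angular methyl (C9). The C2-symmetric lactate arms on iodine shield one face of the planar enol, so only one of the two mirror-image chair foldings is reached; this fixes the absolute sense, and the level of ee is untested (recrystallise 11 if needed). The exocyclic olefin should be favoured because H-7ax is screened by the axial CH2OAr and H-9 is equatorial, orthogonal to the empty p orbital. Closest known reaction types: C–C coupling of silyl enol ethers with π-nucleophiles under PhI(OAc)2/BF3 (enolonium chemistry), enantioselective oxidative cyclisations with lactate-derived aryl-λ3-iodanes, and cation–olefin polycyclisation.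

Step 7
Reactants: 11 bicyclic 3-ketone
Product: 12 7-{[(1S,4aS,8aR)-5,5,8a-trimethyl-2-methylidene-6-oxo-1,2,3,4,4a,5,6,8a-octahydronaphthalen-1-yl]methoxy}-6,8-dimethoxy-2H-chromen-2-one (target)
Conditions: IBX (2.2 equiv), 4-methoxypyridine N-oxide (2.2 equiv), DMSO, 25 °C
Reagents that add atoms: none
Why: IBX dehydrogenation of the ketone introduces C1=C2; C2 is the only enolisable α-position (C4 is quaternary), and C5, C9 and C10 are not α to the carbonyl, so no stereocentre can epimerise.

**Compound list**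
1 | nerol, (2Z)-3,7-dimethylocta-2,6-dien-1-ol | CC(C)=CCC/C(C)=C\CO | starting material
2 | isofraxidin, 7-hydroxy-6,8-dimethoxy-2H-chromen-2-one | COc1cc2ccc(=O)oc2c(OC)c1O | starting material
3 | 7-{[(2Z)-3,7-dimethylocta-2,6-dien-1-yl]oxy}-6,8-dimethoxy-2H-chromen-2-one | CC(C)=CCC/C(C)=C\COc1c(OC)cc2ccc(=O)oc2c1OC | intermediate
4 | 7-{[(2Z,6E)-8-hydroxy-3,7-dimethylocta-2,6-dien-1-yl]oxy}-6,8-dimethoxy-2H-chromen-2-one | OC/C(C)=C/CC/C(C)=C\COc1c(OC)cc2ccc(=O)oc2c1OC | intermediate
5 | 7-{[(2Z,6E)-8-bromo-3,7-dimethylocta-2,6-dien-1-yl]oxy}-6,8-dimethoxy-2H-chromen-2-one | BrC/C(C)=C/CC/C(C)=C\COc1c(OC)cc2ccc(=O)oc2c1OC | intermediate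
6 | 3-methylbut-3-en-2-one (methyl isopropenyl ketone) | CC(=O)C(C)=C | starting material
7 | lithium 3-methylbuta-1,3-dien-2-olate | C=C(C)C(=C)O[Li] | intermediate
8 | 7-{[(2Z,6E)-3,7,11-trimethyl-10-oxododeca-2,6,11-trien-1-yl]oxy}-6,8-dimethoxy-2H-chromen-2-one | C=C(C)C(=O)CC/C(C)=C/CC/C(C)=C\COc1c(OC)cc2ccc(=O)oc2c1OC | intermediate
9 | 7-{[(2Z,6E)-3,7,11-trimethyl-10-(triethylsilyloxy)dodeca-2,6,10-trien-1-yl]oxy}-6,8-dimethoxy-2H-chromen-2-one | CC[Si](CC)(CC)OC(=C(C)C)CC/C(C)=C/CC/C(C)=C\COc1c(OC)cc2ccc(=O)oc2c1OC | intermediate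
10 | O-bound enolonium: acetoxy[2,6-bis(1-methoxy-1-oxopropan-2-yloxy)phenyl]-λ3-iodanyl ether of the C10 enol of 8 (tetrasubstituted enol, chain 2Z,6E; the structure does not show the hand of the iodane) | CC(C)=C(OI(OC(C)=O)c1c(OC(C)C(=O)OC)cccc1OC(C)C(=O)OC)CC/C(C)=C/CC/C(C)=C\COc1c(OC)cc2ccc(=O)oc2c1OC | intermediate
11 | 7-{[(1S,4aS,8aR)-5,5,8a-trimethyl-2-methylidene-6-oxodecahydronaphthalen-1-yl]methoxy}-6,8-dimethoxy-2H-chromen-2-one (trans-fused; CH2OAr axial, anti to the angular methyl) | C=C1CC[C@@H]2C(C)(C)C(=O)CC[C@@]2(C)[C@H]1COc1c(OC)cc2ccc(=O)oc2c1OC | intermediate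
12 | 7-{[(1S,4aS,8aR)-5,5,8a-trimethyl-2-methylidene-6-oxo-1,2,3,4,4a,5,6,8a-octahydronaphthalen-1-yl]methoxy}-6,8-dimethoxy-2H-chromen-2-one | C=C1CC[C@@H]2C(C)(C)C(=O)C=C[C@@]2(C)[C@H]1COc1c(OC)cc2ccc(=O)oc2c1OC | target

**Totals:** 7 steps; longest linear sequence 7 steps (from nerol 1; ketone 6 enters at step 4).

**Steps most likely to fail**

Step 6 is the main risk. The C–C bond-forming mode is new, the enantio-induction is unproven, proton loss could give the endocyclic olefin, and BF3 could ionise the allylic aryl ether before cyclisation. The fallback relays chirality from a carbinol and cyclises by a radical instead of a cation. It sets out from 8: CBS reduction [(S)-Me-CBS, catecholborane, toluene, −78 °C] gives the (10R)-allylic alcohol F1. Cobalt-catalysed Markovnikov hydrochlorination of its 1,1-disubstituted olefin (Co(salen) cat., TsCl, PhSiH3, EtOH) gives the tertiary chlorohydrin F2. K2CO3/MeOH closes the (10R)-10,11-epoxide F3 with retention at the carbinol carbon. Cp2TiCl2 (cat.), Mn, TMSCl and collidine in THF open the epoxide to the tertiary radical, which cyclises chair–chair with the titanoxy group equatorial and ends by Ti-mediated β-hydride loss to the exocyclic olefin, giving the 3-hydroxy bicycle F4. Dess–Martin oxidation returns to the route at 11.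

Step 4 is the second risk: the dienolate comes from a polymerisable enone and could also attack the coumarin. The fallback uses a stabilised carbanion followed by an olefination. It sets out from 5: the dianion of dimethyl (2-oxopropyl)phosphonate (NaH then n-BuLi, THF, 0 °C) is alkylated at its terminal carbon to give the β-keto phosphonate F5. NaH/MeI methylates the carbon between P and C=O to give the α-methyl β-keto phosphonate F6. A Horner–Wadsworth–Emmons reaction with aqueous formaldehyde and K2CO3 forms the α-methylene ketone and rejoins the route at 8.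

Step 2 is the third risk: regioselectivity and over-oxidation usually keep the yield modest. The fallback uses olefin cross-metathesis instead of C–H oxidation. It sets out from 3: cross-metathesis of the terminal isopropylidene with methacrolein (Hoveyda–Grubbs II, CH2Cl2, 40 °C) gives the (2E,6Z)-enal F7. Luche reduction (NaBH4, CeCl3·7H2O, MeOH, −40 °C) rejoins the route at 4.

Further compounds
F1 | step 6 | 7-{[(2Z,6E,10R)-10-hydroxy-3,7,11-trimethyldodeca-2,6,11-trien-1-yl]oxy}-6,8-dimethoxy-2H-chromen-2-one | C=C(C)[C@H](O)CC/C(C)=C/CC/C(C)=C\COc1c(OC)cc2ccc(=O)oc2c1OC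
F2 | step 6 | 7-{[(2Z,6E,10R)-11-chloro-10-hydroxy-3,7,11-trimethyldodeca-2,6-dien-1-yl]oxy}-6,8-dimethoxy-2H-chromen-2-one | CC(C)(Cl)[C@H](O)CC/C(C)=C/CC/C(C)=C\COc1c(OC)cc2ccc(=O)oc2c1OC
F3 | step 6 | 7-{[(2Z,6E)-9-[(2R)-3,3-dimethyloxiran-2-yl]-3,7-dimethylnona-2,6-dien-1-yl]oxy}-6,8-dimethoxy-2H-chromen-2-one | CC1(C)O[C@@H]1CC/C(C)=C/CC/C(C)=C\COc1c(OC)cc2ccc(=O)oc2c1OC
F4 | step 6 | 7-{[(1S,4aS,6R,8aR)-6-hydroxy-5,5,8a-trimethyl-2-methylidenedecahydronaphthalen-1-yl]methoxy}-6,8-dimethoxy-2H-chromen-2-one | C=C1CC[C@@H]2C(C)(C)[C@H](O)CC[C@@]2(C)[C@H]1COc1c(OC)cc2ccc(=O)oc2c1OC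
F5 | step 4 | dimethyl [(5E,9Z)-11-(6,8-dimethoxy-2-oxo-2H-chromen-7-yloxy)-5,9-dimethyl-2-oxoundeca-5,9-dien-1-yl]phosphonate | COP(=O)(OC)CC(=O)CC/C(C)=C/CC/C(C)=C\COc1c(OC)cc2ccc(=O)oc2c1OC
F6 | step 4 | dimethyl [(6E,10Z)-12-(6,8-dimethoxy-2-oxo-2H-chromen-7-yloxy)-6,10-dimethyl-3-oxododeca-6,10-dien-2-yl]phosphonate (racemic at C2) | COP(=O)(OC)C(C)C(=O)CC/C(C)=C/CC/C(C)=C\COc1c(OC)cc2ccc(=O)oc2c1OC
F7 | step 2 | (2E,6Z)-8-(6,8-dimethoxy-2-oxo-2H-chromen-7-yloxy)-2,6-dimethylocta-2,6-dienal | O=C/C(C)=C/CC/C(C)=C\COc1c(OC)cc2ccc(=O)oc2c1OC
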